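**Retrosynthetic overview**
1. Target ⇒ acrylate of the 6β-hydroxyl + 3-iodophenol (Mizoroki–Heck makes the cinnamate C–C bond last); acrylate ⇒ eudesmane-4β,6β-diol + acryloyl chloride.
2. Diol ⇒ trans-fused 4β-hydroxy-6-ketone (hydride from the α-face sets C6).
3. Ring B: cyclohexanone ⇒ cyclopentanone of a hydrindanone ketol by one-carbon ring expansion with 1-diazo-2-methylpropane (from 2-methylpropanal), which brings in the CH(i-Pr) carbon; base equilibration then fixes the isopropyl and ring-fusion centres.
4. Hydrindanone ketol (ring A, quaternary methyl carbon, tertiary carbinol) ⇒ 3-methylcyclopent-2-en-1-one + 5-iodopentan-2-one by an asymmetric conjugate addition/aldol cascade.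
5. Ring order: five-membered ring bought → ring A by aldol → ring B by expanding the five-membered ring to six.

Assumption: L1 is the zwitterionic NHC precursor 2-[trans-3-(2,6-diethylphenyl)-4,5-diphenyl-4,5-dihydro-1H-imidazol-3-ium-1-yl]benzenesulfonate; the enantiomer that gives the R quaternary carbon in step 1 is meant.

**Step 1**
Reactants: 1 3-methylcyclopent-2-en-1-one; 2 5-iodopentan-2-one
Product: 5 (3aR,7S,7aS)-7-hydroxy-3a,7-dimethyloctahydro-1H-inden-1-one, via 4-oxopentylzinc iodide 3 (not isolated), via iodozinc enolate 4 (not isolated)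
Conditions: 2, Zn dust, LiCl, THF, 25 °C; then 1, Cu(OTf)2 (5 mol %), L1 (6 mol %), NaOt-Bu (12 mol %), THF, −30 → 23 °C; aq. NH4Cl
Reagents that add atoms: none
Why: Proposed new method: the NHC–copper catalyst formed in situ from Cu(OTf)2 and L1 (divalent copper is reduced to monovalent copper by the organozinc) takes the alkyl group from RZnI·LiCl while the sulfonate arm holds the zinc that activates the enone carbonyl, and alkyl transfer through a trivalent copper intermediate to one face of C3 sets the R quaternary centre; the regiodefined iodozinc enolate 4 then adds to its own methyl ketone through a zinc-chelated chair transition state (the tether forces the cis ring fusion, chelation of both oxygens to zinc puts the new hydroxyl cis to the angular methyl); the closest known reaction types are the copper-catalysed asymmetric conjugate addition of dialkylzinc, alkylaluminium and Grignard reagents to 3-substituted cycloalkenones and the copper-catalysed conjugate addition–aldol cyclisation of organozincs with keto-enones, whereas a ketone-bearing alkylzinc halide as nucleophile with ring closure onto its own carbonyl has not been shown.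

**Step 2**
Reactants: 6 2-methylpropanal
Product: 7 (2-methylpropylidene)hydrazine (isobutyraldehyde hydrazone)
Conditions: N2H4·H2O (5 equiv), Et2O, 0 → 23 °C; dried over KOH, used at once
Reagents that add atoms: hydrazine (as the monohydrate), NN
Why: Hydrazone condensation, with excess hydrazine to suppress azine formation; no stereocentre is formed.

**Step 3**
Reactants: 5 (3aR,7S,7aS)-7-hydroxy-3a,7-dimethyloctahydro-1H-inden-1-one; 7 (2-methylpropylidene)hydrazine
Product: 10 (2S,4aR,8S,8aR)-8-hydroxy-4a,8-dimethyl-2-(propan-2-yl)octahydronaphthalen-1(2H)-one, via 1-diazo-2-methylpropane 8 (not isolated), via cis-fused ring-expanded ketol 9 (not isolated)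
Conditions: 7, (COCl)2, DMSO, THF, −78 °C, then Et3N; cold filtrate added to 5, Sc(OTf)3 (10 mol %), CH2Cl2, −78 → −20 °C; aq. NaHCO3; crude, K2CO3 (0.3 equiv), MeOH, 23 °C
Reagents that add atoms: none
Why: Lewis acid-catalysed diazoalkane–ketone homologation (Tiffeneau–Demjanov-type ring expansion): the Sc(OTf)3-activated cyclopentanone adds the diazo carbon of 8 and the unhindered CH2–C(=O) bond migrates (1,2-shift) with loss of N2 rather than the methine flanked by two quaternary carbons, so CH(i-Pr) is inserted between C=O and CH2; K2CO3/MeOH then equilibrates C2 and C8a by enolisation and reversible retro-aldol/aldol to the thermodynamic isomer (trans-decalin, equatorial isopropyl, axial tertiary OH hydrogen-bonded to C=O with its methyl equatorial, the C8 epimer being disfavoured by a methyl/methyl 1,3-diaxial clash).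

**Step 4**
Reactants: 10 (2S,4aR,8S,8aR)-8-hydroxy-4a,8-dimethyl-2-(propan-2-yl)octahydronaphthalen-1(2H)-one
Product: 11 (1S,4aR,7S,8R,8aS)-1,4a-dimethyl-7-(propan-2-yl)decahydronaphthalene-1,8-diol (eudesmane-4β,6β-diol)
Conditions: LiBH(s-Bu)3 (2.5 equiv), THF, −78 → 0 °C; NaOH, H2O2
Reagents that add atoms: none
Why: Diastereoselective ketone reduction with a bulky hydride: the β-face (axial trajectory) is blocked by the 1,3-diaxial angular methyl and the axial tertiary hydroxyl, so hydride enters equatorially from the α-face and gives the axial 8R (6β) alcohol, syn to the tertiary hydroxyl.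

**Step 5**
Reactants: 11 (1S,4aR,7S,8R,8aS)-1,4a-dimethyl-7-(propan-2-yl)decahydronaphthalene-1,8-diol; 12 prop-2-enoyl chloride (acryloyl chloride)
Product: 13 (1R,2S,4aR,8S,8aS)-8-hydroxy-4a,8-dimethyl-2-(propan-2-yl)decahydronaphthalen-1-yl prop-2-enoate
Conditions: 12 (2 equiv), Et3N, DMAP (10 mol %), CH2Cl2, 0 → 23 °C
Reagents that add atoms: none
Why: DMAP-catalysed O-acylation: only the secondary hydroxyl reacts, the tertiary one being inert under these conditions and serving as a hydrogen-bond acceptor for its 1,3-diaxial neighbour; no stereocentre is touched.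

**Step 6**
Reactants: 13 (1R,2S,4aR,8S,8aS)-8-hydroxy-4a,8-dimethyl-2-(propan-2-yl)decahydronaphthalen-1-yl prop-2-enoate; 14 3-iodophenol
Product: 15 (1R,2S,4aR,8S,8aS)-8-hydroxy-4a,8-dimethyl-2-(propan-2-yl)decahydronaphthalen-1-yl (2E)-3-(3-hydroxyphenyl)prop-2-enoate (CNP0283603.1)
Conditions: Pd(OAc)2 (5 mol %), P(o-tol)3 (10 mol %), Et3N, MeCN, 80 °C
Reagents that add atoms: none
Why: Mizoroki–Heck reaction: oxidative addition of the aryl iodide to zerovalent palladium, syn-carbopalladation of the acrylate and syn β-hydride elimination give the E cinnamate; the free phenol and the tertiary alcohol are tolerated, so no protecting group is needed.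

**Compound list**
1 | 3-methylcyclopent-2-en-1-one | CC1=CC(=O)CC1 | starting material
2 | 5-iodopentan-2-one | CC(=O)CCCI | starting material
3 | 4-oxopentylzinc iodide | CC(=O)CCC[Zn]I | intermediate
4 | iodozinc (3R)-3-methyl-3-(4-oxopentyl)cyclopent-1-en-1-olate | I[Zn]OC1=C[C@](C)(CCCC(C)=O)CC1 | intermediate
5 | (3aR,7S,7aS)-7-hydroxy-3a,7-dimethyloctahydro-1H-inden-1-one | O=C1CC[C@@]2(C)CCC[C@](C)(O)[C@H]21 | intermediate
6 | 2-methylpropanal | CC(C)C=O | starting material
7 | (2-methylpropylidene)hydrazine | CC(C)C=NN | intermediate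
8 | 1-diazo-2-methylpropane | CC(C)C=[N+]=[N-] | intermediate
9 | (4aR,8S,8aS)-8-hydroxy-4a,8-dimethyl-2-(propan-2-yl)octahydronaphthalen-1(2H)-one, cis-fused, mixture of C2 epimers | CC(C)C1CC[C@@]2(C)CCC[C@](C)(O)[C@H]2C1=O | intermediate
10 | (2S,4aR,8S,8aR)-8-hydroxy-4a,8-dimethyl-2-(propan-2-yl)octahydronaphthalen-1(2H)-one | CC(C)[C@@H]1CC[C@@]2(C)CCC[C@](C)(O)[C@@H]2C1=O | intermediate
11 | (1S,4aR,7S,8R,8aS)-1,4a-dimethyl-7-(propan-2-yl)decahydronaphthalene-1,8-diol | CC(C)[C@@H]1CC[C@@]2(C)CCC[C@](C)(O)[C@@H]2[C@@H]1O | intermediate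
12 | prop-2-enoyl chloride | C=CC(=O)Cl | starting material
13 | (1R,2S,4aR,8S,8aS)-8-hydroxy-4a,8-dimethyl-2-(propan-2-yl)decahydronaphthalen-1-yl prop-2-enoate | CC(C)[C@@H]1CC[C@@]2(C)CCC[C@](C)(O)[C@@H]2[C@@H]1OC(=O)C=C | intermediate
14 | 3-iodophenol | Oc1cccc(I)c1 | starting material
15 | (1R,2S,4aR,8S,8aS)-8-hydroxy-4a,8-dimethyl-2-(propan-2-yl)decahydronaphthalen-1-yl (2E)-3-(3-hydroxyphenyl)prop-2-enoate | CC(C)[C@@H]1CC[C@@]2(C)CCC[C@](C)(O)[C@@H]2[C@@H]1OC(=O)/C=C/c1cccc(O)c1 | target

**Step count**
Total steps: 6. Longest linear sequence: 5 (steps 1, 3, 4, 5, 6); step 2 is a one-step side branch.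

**Three steps most likely to fail**

Step 1 (the proposed new cascade). Risks are low reactivity of an alkylzinc halide toward a β,β-disubstituted cyclopentenone, insufficient enantioselectivity, and an aldol that stops or gives the C7 epimer. A C7 epimer would still converge in step 3 through retro-aldol/aldol equilibration. Fallback with known chemistry, setting out from 2 and coming back at 5: 2 is protected with ethane-1,2-diol (TsOH, toluene, Dean–Stark) as 2-(3-iodopropyl)-2-methyl-1,3-dioxolane F1. Mg in THF converts it into iodo[3-(2-methyl-1,3-dioxolan-2-yl)propyl]magnesium F2, which adds 1,2 to purchased 3-methoxycyclopent-2-en-1-one F3 (eight non-hydrogen atoms). Work-up with 1 M HCl brings about enol-ether hydrolysis with allylic transposition (Stork–Danheiser) and ketal cleavage to give 3-(4-oxopentyl)cyclopent-2-en-1-one F4. Copper-catalysed asymmetric conjugate addition of Me3Al (Cu(OTf)2, L1 or its enantiomer, THF, −78 °C) is an established way to build methyl-bearing quaternary centres on 3-alkylcyclopentenones. On warming, the regiodefined aluminium enolate closes onto the side-chain ketone and gives 5.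

Step 3 (ring expansion and equilibration). Risks are O-alkylation or retro-aldol of the free β-hydroxy ketone under Lewis acid, loss of the unstabilised diazoalkane by 1,2-hydride shift before it adds to the hindered ketone, and dehydration to the enone during the base treatment. The equatorial preference of an isopropyl group next to a ketone is also modest (about 3:1, as in menthone/isomenthone), so the minor C2 epimer of 10 must be separated and resubmitted to K2CO3/MeOH. Fallback setting out from 5 and coming back at 10: the tertiary hydroxyl is masked first with N-(trimethylsilyl)imidazole (CH2Cl2, 23 °C) to give (3aR,7S,7aS)-3a,7-dimethyl-7-[(trimethylsilyl)oxy]octahydro-1H-inden-1-one F5. The same Sc(OTf)3-catalysed insertion of 8 is then run on this β-silyloxy ketone, which can neither chelate nor fragment, to give (4aR,8S,8aS)-4a,8-dimethyl-2-(propan-2-yl)-8-[(trimethylsilyl)oxy]octahydronaphthalen-1(2H)-one F6 as a C2 epimer mixture. K2CO3/MeOH then removes the silyl ether and equilibrates to 10.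

Step 5 (acylation of the hindered axial alcohol). The 6β-hydroxyl is flanked by the isopropyl group and is 1,3-diaxial to the angular methyl, and acryloyl chloride polymerises under forcing conditions. Fallback setting out from 11 and coming back at 13: a masked acrylate is used. 11 is acylated with 3-chloropropanoyl chloride (pyridine, DMAP, 50 °C), which withstands heating, to give (1R,2S,4aR,8S,8aS)-8-hydroxy-4a,8-dimethyl-2-(propan-2-yl)decahydronaphthalen-1-yl 3-chloropropanoate F7. Elimination of HCl with Et3N (CH2Cl2, 40 °C) then gives 13.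

**Further compounds**
F1 | step 1 | 2-(3-iodopropyl)-2-methyl-1,3-dioxolane | CC1(CCCI)OCCO1
F2 | step 1 | iodo[3-(2-methyl-1,3-dioxolan-2-yl)propyl]magnesium | CC1(CCC[Mg]I)OCCO1
F3 | step 1 | 3-methoxycyclopent-2-en-1-one (purchased) | COC1=CC(=O)CC1
F4 | step 1 | 3-(4-oxopentyl)cyclopent-2-en-1-one | CC(=O)CCCC1=CC(=O)CC1
F5 | step 3 | (3aR,7S,7aS)-3a,7-dimethyl-7-[(trimethylsilyl)oxy]octahydro-1H-inden-1-one | O=C1CC[C@@]2(C)CCC[C@](C)(O[Si](C)(C)C)[C@H]21
F6 | step 3 | (4aR,8S,8aS)-4a,8-dimethyl-2-(propan-2-yl)-8-[(trimethylsilyl)oxy]octahydronaphthalen-1(2H)-one, C2 epimers | CC(C)C1CC[C@@]2(C)CCC[C@](C)(O[Si](C)(C)C)[C@H]2C1=O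
F7 | step 5 | (1R,2S,4aR,8S,8aS)-8-hydroxy-4a,8-dimethyl-2-(propan-2-yl)decahydronaphthalen-1-yl 3-chloropropanoate | CC(C)[C@@H]1CC[C@@]2(C)CCC[C@](C)(O)[C@@H]2[C@@H]1OC(=O)CCCl
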